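**Retrosynthetic overview**

1. Rings are lettered A (2,4,6-trihydroxyphenyl end) to H (3,4,5-trihydroxyphenyl end). The target 28 comes from its 21-fold methyl ether 27 by BBr3, and 27 from ABC iodide 15 and DEFGH phenol 26 by a copper-catalysed C6(ring C)–O(ring D) etherification.
2. The strategy rests on rings C, E and G: each has two aryloxy groups on the adjacent carbons C1 and C6, next to the oxygen at C5. This is the 1,2-adduct pattern of 3,4,5-trimethoxybenzyne, so O(ring B)–C1(ring C) and C6–I are made together by aryne oxy-iodination of the AB phenoxide.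
3. The same reaction on 19 gives the benzyl-capped two-ring iodide 22, which serves as rings D–E and again as rings F–G. Two copies of 22 and 3,4,5-trimethoxyphenol give 26 by alternating copper etherification and hydrogenolysis.
4. AB phenol 5 comes from SNAr then Dakin oxidation. Aryne precursor 11 comes from 3,4,5-trimethoxyphenol by bromination, O-silylation and retro-Brook shift with triflation.
5. No ring is built; all eight benzene rings are bought. They are joined in the order A–B, then C; D–E (= F–G); G–H, then E–F; last C–D.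

Key step: step 6

Remark: the target has no stereocentre and no configurationally stable axis, so nothing stereochemical has to be set; rings E and G are numbered like ring C (C1 carries the oxygen to the preceding ring, C6 the oxygen to the following ring).

**Route**

Step 1
Reactants: 1 2,4,6-trimethoxyphenol; 2 4-fluoro-2,6-dimethoxybenzaldehyde
Product: 3 2,6-dimethoxy-4-(2,4,6-trimethoxyphenoxy)benzaldehyde
Conditions: K2CO3, DMF, 110 °C
Reagents that add atoms: none
Why: SNAr, in which the para-formyl group activates the C–F bond toward the electron-rich phenoxide and fluoride is the only good leaving group on the ring.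

Step 2
Reactants: 3 2,6-dimethoxy-4-(2,4,6-trimethoxyphenoxy)benzaldehyde
Product: 5 AB dimer phenol 2,6-dimethoxy-4-(2,4,6-trimethoxyphenoxy)phenol, via AB aryl formate 4 (not isolated)
Conditions: mCPBA, CH2Cl2, 0 °C to rt; then K2CO3 (cat.), MeOH, rt
Reagents that add atoms: mCPBA (3-chloroperoxybenzoic acid), OOC(=O)c1cccc(Cl)c1
Why: Dakin-type Baeyer–Villiger oxidation, in which the aryl group with two ortho and one para oxygen donors migrates in preference to hydride and the formate is cleaved by methanolysis.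

Step 3
Reactants: 6 3,4,5-trimethoxyphenol
Product: 7 2-bromo-3,4,5-trimethoxyphenol
Conditions: NBS (1.0 equiv), CH2Cl2, −78 to 0 °C
Reagents that add atoms: N-bromosuccinimide, O=C1CCC(=O)N1Br
Why: Electrophilic aromatic bromination; the two free positions ortho to the hydroxyl are equivalent, so one equivalent of NBS at low temperature should give a single monobromide.

Step 4
Reactants: 7 2-bromo-3,4,5-trimethoxyphenol
Product: 8 (2-bromo-3,4,5-trimethoxyphenoxy)trimethylsilane
Conditions: HMDS, THF, reflux; evaporation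
Reagents that add atoms: hexamethyldisilazane, C[Si](C)(C)N[Si](C)(C)C
Why: O-silylation of a phenol with HMDS, driven by loss of ammonia.

Step 5
Reactants: 8 (2-bromo-3,4,5-trimethoxyphenoxy)trimethylsilane
Product: 11 3,4,5-trimethoxy-2-(trimethylsilyl)phenyl trifluoromethanesulfonate, via aryllithium 9 (not isolated), via lithium 2-silylphenoxide 10 (not isolated)
Conditions: n-BuLi, THF, −78 °C; then Tf2O, −78 °C to rt
Reagents that add atoms: trifluoromethanesulfonic anhydride, O=S(=O)(OS(=O)(=O)C(F)(F)F)C(F)(F)F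
Why: Bromine–lithium exchange followed by 1,3 O-to-C silyl migration (retro-Brook rearrangement) and triflation of the lithium phenoxide, the standard entry to ortho-silylaryl triflates.

Step 6
Reactants: 5 AB dimer phenol 2,6-dimethoxy-4-(2,4,6-trimethoxyphenoxy)phenol; 11 3,4,5-trimethoxy-2-(trimethylsilyl)phenyl trifluoromethanesulfonate
Product: 15 ABC trimer iodide 2-[4-(2-iodo-3,4,5-trimethoxyphenoxy)-3,5-dimethoxyphenoxy]-1,3,5-trimethoxybenzene, via potassium phenoxide of the AB dimer 12 (not isolated), via 3,4,5-trimethoxybenzyne 13 (not isolated), via ring C aryl anion 14 (not isolated)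
Conditions: KH, DME, 0 °C; then n-C6F13I (3 equiv), CsF, 18-crown-6, slow addition of 11 (1.5 equiv), DME, 0 °C to rt, dark, argon
Reagents that add atoms: perfluorohexyl iodide (tridecafluoro-1-iodohexane), FC(F)(F)C(F)(F)C(F)(F)C(F)(F)C(F)(F)C(F)(F)I
Why: Proposed new method: fluoride strips the silyl group of 11 and triflate leaves to give aryne 13; the pre-formed, proton-free phenoxide 12 adds to the aryne carbon remote from the flanking methoxy group (C1 of ring C), and the resulting aryl anion 14 at C6 takes iodine from perfluorohexyl iodide by halogen-bond-assisted transfer faster than it can find a proton. The closest known reaction types are the fluoride-triggered aryne O-arylation of phenols, which accepts 2,6-disubstituted phenoxides at room temperature, and aryne three-component couplings in which a heteroatom anion adds and a perfluoroalkyl iodide hands iodine to the aryl anion; pairing a phenoxide with iodine transfer is the untested part. No ring is closed and no stereocentre arises. The step needs regioselectivity (oxygen at C1, iodine at C6) and chemoselectivity (iodination, not protonation). The first rests on the inductive pull of the C5 methoxy group, which distorts the aryne toward attack at the distal carbon and stabilises the negative charge building up at C6; the second rests on the absence of any O–H or acidic C–H (KH as base, DME in place of acetonitrile) and on an excess of the iodine donor. Working in the dark should suppress electron transfer from the electron-rich phenoxide to the perfluoroalkyl iodide.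

Step 7
Reactants: 16 4-hydroxy-2,6-dimethoxybenzaldehyde
Product: 17 4-(benzyloxy)-2,6-dimethoxybenzaldehyde
Conditions: BnBr, K2CO3, DMF, rt
Reagents that add atoms: benzyl bromide, BrCc1ccccc1
Why: Williamson etherification of an acidic para-formyl phenol with a reactive benzylic halide.

Step 8
Reactants: 17 4-(benzyloxy)-2,6-dimethoxybenzaldehyde
Product: 19 4-(benzyloxy)-2,6-dimethoxyphenol, via 4-(benzyloxy)-2,6-dimethoxyphenyl formate 18 (not isolated)
Conditions: mCPBA, CH2Cl2, 0 °C to rt; then K2CO3 (cat.), MeOH, rt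
Reagents that add atoms: mCPBA (3-chloroperoxybenzoic acid), OOC(=O)c1cccc(Cl)c1
Why: Dakin-type Baeyer–Villiger oxidation as in step 2, with migration of the trioxygenated aryl group and methanolysis of the formate; the benzyl ether is inert.

Step 9
Reactants: 19 4-(benzyloxy)-2,6-dimethoxyphenol; 11 3,4,5-trimethoxy-2-(trimethylsilyl)phenyl trifluoromethanesulfonate
Product: 22 two-ring iodide 5-(benzyloxy)-2-(2-iodo-3,4,5-trimethoxyphenoxy)-1,3-dimethoxybenzene, via potassium 4-(benzyloxy)-2,6-dimethoxyphenoxide 20 (not isolated), via ring E aryl anion 21 (not isolated)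
Conditions: KH, DME, 0 °C; then n-C6F13I (3 equiv), CsF, 18-crown-6, slow addition of 11 (1.5 equiv), DME, 0 °C to rt, dark, argon
Reagents that add atoms: perfluorohexyl iodide (tridecafluoro-1-iodohexane), FC(F)(F)C(F)(F)C(F)(F)C(F)(F)C(F)(F)C(F)(F)I
Why: Proposed new method: as in step 6, fluoride releases from 11 the same 3,4,5-trimethoxybenzyne (13), phenoxide 20 adds to its carbon remote from the flanking methoxy group and the ortho aryl anion 21 abstracts iodine from perfluorohexyl iodide, the closest known reaction types being aryne O-arylation of hindered phenols and aryne three-component coupling of heteroatom anions with iodine donors; the benzyl ether is inert to fluoride and to the short-lived aryl anion.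

Step 10
Reactants: 22 two-ring iodide 5-(benzyloxy)-2-(2-iodo-3,4,5-trimethoxyphenoxy)-1,3-dimethoxybenzene; 6 3,4,5-trimethoxyphenol
Product: 23 benzyl-capped FGH trimer 5-(benzyloxy)-1,3-dimethoxy-2-[3,4,5-trimethoxy-2-(3,4,5-trimethoxyphenoxy)phenoxy]benzene
Conditions: CuI (cat.), picolinic acid, K3PO4, DMSO, 100 °C; 6 (2 equiv)
Reagents that add atoms: none
Why: Ullmann diaryl ether synthesis with the CuI–picolinic acid system, which suits ortho-substituted aryl iodides, helped by an excess of the unhindered, electron-rich phenol.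

Step 11
Reactants: 23 benzyl-capped FGH trimer
Product: 24 FGH trimer phenol 3,5-dimethoxy-4-[3,4,5-trimethoxy-2-(3,4,5-trimethoxyphenoxy)phenoxy]phenol
Conditions: H2 (1 atm), Pd/C, EtOAc–MeOH, rt
Reagents that add atoms: none
Why: Hydrogenolysis of a benzyl aryl ether; diaryl and methyl aryl ethers are untouched and no halogen is left in the molecule.

Step 12
Reactants: 22 two-ring iodide 5-(benzyloxy)-2-(2-iodo-3,4,5-trimethoxyphenoxy)-1,3-dimethoxybenzene; 24 FGH trimer phenol
Product: 25 benzyl-capped DEFGH pentamer (22 with iodine replaced by the phenol oxygen of 24)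
Conditions: CuI (cat.), picolinic acid, K3PO4, DMSO, 100 °C; 22 (1.3 equiv)
Reagents that add atoms: none
Why: Ullmann diaryl ether synthesis as in step 10, here with the more accessible iodide 22 in excess over the unhindered ring F phenol.

Step 13
Reactants: 25 benzyl-capped DEFGH pentamer
Product: 26 DEFGH pentamer phenol (free hydroxyl at C1 of ring D, para to the oxygen that leads to ring E)
Conditions: H2 (1 atm), Pd/C, EtOAc–MeOH, rt
Reagents that add atoms: none
Why: Hydrogenolysis of the benzyl aryl ether as in step 11.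

Step 14
Reactants: 15 ABC trimer iodide; 26 DEFGH pentamer phenol
Product: 27 permethylated octamer (the target with all 21 hydroxyl groups as methyl ethers)
Conditions: CuI (20 mol%), picolinic acid (40 mol%), K3PO4, DMSO, 100 °C; 15 (1.3 equiv)
Reagents that add atoms: none
Why: Ullmann diaryl ether synthesis between the C6 iodide of ring C and the unhindered ring D phenol, the same bond type as in steps 10 and 12.

Step 15
Reactants: 27 permethylated octamer
Product: 28 target CNP0206369.0
Conditions: BBr3 (excess, about 3 equiv per methoxy group), CH2Cl2, −78 °C to rt, argon; then MeOH, H2O, 0 °C; degassed solvents for isolation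
Reagents that add atoms: none
Why: Lewis acid cleavage of aryl methyl ethers by BBr3 (bromide attacks the methyl group of the boron-bound ether), which leaves diaryl ethers intact.

**Compound list**

1 | 2,4,6-trimethoxyphenol | COc1cc(OC)c(O)c(OC)c1 | starting material
2 | 4-fluoro-2,6-dimethoxybenzaldehyde | COc1cc(F)cc(OC)c1C=O | starting material
3 | 2,6-dimethoxy-4-(2,4,6-trimethoxyphenoxy)benzaldehyde | COc1cc(OC)c(Oc2cc(OC)c(C=O)c(OC)c2)c(OC)c1 | intermediate
4 | 2,6-dimethoxy-4-(2,4,6-trimethoxyphenoxy)phenyl formate | COc1cc(OC)c(Oc2cc(OC)c(OC=O)c(OC)c2)c(OC)c1 | intermediate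
5 | AB dimer phenol, 2,6-dimethoxy-4-(2,4,6-trimethoxyphenoxy)phenol | COc1cc(OC)c(Oc2cc(OC)c(O)c(OC)c2)c(OC)c1 | intermediate
6 | 3,4,5-trimethoxyphenol | COc1cc(O)cc(OC)c1OC | starting material
7 | 2-bromo-3,4,5-trimethoxyphenol | COc1cc(O)c(Br)c(OC)c1OC | intermediate
8 | (2-bromo-3,4,5-trimethoxyphenoxy)trimethylsilane | COc1cc(O[Si](C)(C)C)c(Br)c(OC)c1OC | intermediate
9 | [2,3,4-trimethoxy-6-(trimethylsilyloxy)phenyl]lithium | COc1cc(O[Si](C)(C)C)c([Li])c(OC)c1OC | intermediate
10 | lithium 3,4,5-trimethoxy-2-(trimethylsilyl)phenoxide | COc1cc([O-])c([Si](C)(C)C)c(OC)c1OC.[Li+] | intermediate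
11 | 3,4,5-trimethoxy-2-(trimethylsilyl)phenyl trifluoromethanesulfonate | COc1cc(OS(=O)(=O)C(F)(F)F)c([Si](C)(C)C)c(OC)c1OC | intermediate
12 | potassium 2,6-dimethoxy-4-(2,4,6-trimethoxyphenoxy)phenoxide | COc1cc(OC)c(Oc2cc(OC)c([O-])c(OC)c2)c(OC)c1.[K+] | intermediate
13 | 3,4,5-trimethoxybenzyne (1,2-didehydro-3,4,5-trimethoxybenzene) | COC1=C(OC)C(OC)=CC#C1 | intermediate
14 | potassium salt of the ABC trimer carbanion at C6 of ring C | COc1cc(OC)c(Oc2cc(OC)c(Oc3cc(OC)c(OC)c(OC)[c-]3)c(OC)c2)c(OC)c1.[K+] | intermediate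
15 | ABC trimer iodide, 2-[4-(2-iodo-3,4,5-trimethoxyphenoxy)-3,5-dimethoxyphenoxy]-1,3,5-trimethoxybenzene | COc1cc(OC)c(Oc2cc(OC)c(Oc3cc(OC)c(OC)c(OC)c3I)c(OC)c2)c(OC)c1 | intermediate
16 | 4-hydroxy-2,6-dimethoxybenzaldehyde | COc1cc(O)cc(OC)c1C=O | starting material
17 | 4-(benzyloxy)-2,6-dimethoxybenzaldehyde | COc1cc(OCc2ccccc2)cc(OC)c1C=O | intermediate
18 | 4-(benzyloxy)-2,6-dimethoxyphenyl formate | COc1cc(OCc2ccccc2)cc(OC)c1OC=O | intermediate
19 | 4-(benzyloxy)-2,6-dimethoxyphenol | COc1cc(OCc2ccccc2)cc(OC)c1O | intermediate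
20 | potassium 4-(benzyloxy)-2,6-dimethoxyphenoxide | COc1cc(OCc2ccccc2)cc(OC)c1[O-].[K+] | intermediate
21 | potassium salt of the carbanion of 22 at the iodine-bearing carbon (C6 of ring E) | COc1cc(OCc2ccccc2)cc(OC)c1Oc1cc(OC)c(OC)c(OC)[c-]1.[K+] | intermediate
22 | 5-(benzyloxy)-2-(2-iodo-3,4,5-trimethoxyphenoxy)-1,3-dimethoxybenzene | COc1cc(OCc2ccccc2)cc(OC)c1Oc1cc(OC)c(OC)c(OC)c1I | intermediate
23 | 5-(benzyloxy)-1,3-dimethoxy-2-[3,4,5-trimethoxy-2-(3,4,5-trimethoxyphenoxy)phenoxy]benzene | COc1cc(OCc2ccccc2)cc(OC)c1Oc1cc(OC)c(OC)c(OC)c1Oc1cc(OC)c(OC)c(OC)c1 | intermediate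
24 | 3,5-dimethoxy-4-[3,4,5-trimethoxy-2-(3,4,5-trimethoxyphenoxy)phenoxy]phenol | COc1cc(O)cc(OC)c1Oc1cc(OC)c(OC)c(OC)c1Oc1cc(OC)c(OC)c(OC)c1 | intermediate
25 | benzyl-capped DEFGH pentamer, 5-(benzyloxy)-2-{2-[3,5-dimethoxy-4-(3,4,5-trimethoxy-2-(3,4,5-trimethoxyphenoxy)phenoxy)phenoxy]-3,4,5-trimethoxyphenoxy}-1,3-dimethoxybenzene | COc1cc(OCc2ccccc2)cc(OC)c1Oc1cc(OC)c(OC)c(OC)c1Oc1cc(OC)c(Oc2cc(OC)c(OC)c(OC)c2Oc2cc(OC)c(OC)c(OC)c2)c(OC)c1 | intermediate
26 | DEFGH pentamer phenol, 4-{2-[3,5-dimethoxy-4-(3,4,5-trimethoxy-2-(3,4,5-trimethoxyphenoxy)phenoxy)phenoxy]-3,4,5-trimethoxyphenoxy}-3,5-dimethoxyphenol | COc1cc(O)cc(OC)c1Oc1cc(OC)c(OC)c(OC)c1Oc1cc(OC)c(Oc2cc(OC)c(OC)c(OC)c2Oc2cc(OC)c(OC)c(OC)c2)c(OC)c1 | intermediate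
27 | permethylated octamer (rings A to H, 21 methoxy groups) | COc1cc(OC)c(Oc2cc(OC)c(Oc3cc(OC)c(OC)c(OC)c3Oc3cc(OC)c(Oc4cc(OC)c(OC)c(OC)c4Oc4cc(OC)c(Oc5cc(OC)c(OC)c(OC)c5Oc5cc(OC)c(OC)c(OC)c5)c(OC)c4)c(OC)c3)c(OC)c2)c(OC)c1 | intermediate
28 | CNP0206369.0 (rings A to H, 21 free hydroxyl groups) | Oc1cc(O)c(Oc2cc(O)c(Oc3cc(O)c(O)c(O)c3Oc3cc(O)c(Oc4cc(O)c(O)c(O)c4Oc4cc(O)c(Oc5cc(O)c(O)c(O)c5Oc5cc(O)c(O)c(O)c5)c(O)c4)c(O)c3)c(O)c2)c(O)c1 | target

**Step count and risk**

Total step count: 15. Longest linear sequence: 10 steps (3, 4, 5, 9, 10, 11, 12, 13, 14, 15).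

Steps most likely to fail:

1. Step 6. The aryl anion may be protonated before iodine transfer, or the phenoxide may be lost by electron transfer to the iodine donor or by addition to the perfluoroalkene that the spent donor sheds, so that the C6 iodide does not form cleanly. The fallback uses known chemistry, sets out from 5 and comes back at 15. Commercial 5-iodo-1,2,3-trimethoxybenzene (COc1cc(I)cc(OC)c1OC) is brominated with NBS in MeCN to 2-bromo-1-iodo-3,4,5-trimethoxybenzene F1. A chemoselective Ullmann etherification of 5 at the C–I bond of F1 (CuI, picolinic acid, K3PO4, DMSO, 90 °C) should give the ABC trimer bromide F2, which carries bromine at C6 of ring C. Copper-catalysed aromatic halogen exchange (CuI, NaI, trans-N,N'-dimethylcyclohexane-1,2-diamine, dioxane, 110 °C) then converts F2 into 15.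

2. Step 9. The same processes as in step 6 threaten it, and the hydroquinone-type phenoxide 20 is in addition the more easily oxidised. The fallback uses known chemistry, sets out from 19 and comes back at 22. Ullmann etherification of 19 at the C–I bond of the 2-bromo-1-iodo-3,4,5-trimethoxybenzene F1 of the first fallback (CuI, picolinic acid, K3PO4, DMSO, 90 °C) should give 5-(benzyloxy)-2-(2-bromo-3,4,5-trimethoxyphenoxy)-1,3-dimethoxybenzene F3. The same halogen exchange (CuI, NaI, trans-N,N'-dimethylcyclohexane-1,2-diamine, dioxane, 110 °C) converts F3 into 22.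

3. Step 14. Protodeiodination and catalyst deactivation may outrun C–O bond formation, because a doubly ortho-substituted iodide and a large phenol have to be joined close to 1:1. The fallback sets out from 15 and comes back at 27; it grows the trimer with monomers and moves the fragment union to the E–F junction. Iodide 15 is coupled under the conditions of step 10 with monomeric phenol 16 (3 equiv) to the ABCD tetramer aldehyde F4. Dakin oxidation as in step 2 leads through the ABCD tetramer formate F5 to the ABCD tetramer phenol F6, whose hydroxyl lies between the two methoxy groups of ring D. The oxy-iodination of step 6 with triflate 11, by then tested on 5 and 19, leads through the tetramer potassium phenoxide F7 and the pentamer aryl anion F8 to the ABCDE pentamer iodide F9. F9 is joined with the trimer phenol 24, which is cheaper than 26 and can be used in excess, under the conditions of step 12 to give 27.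

**Further compounds**

F1 | step 6 | 2-bromo-1-iodo-3,4,5-trimethoxybenzene | COc1cc(I)c(Br)c(OC)c1OC
F2 | step 6 | ABC trimer bromide, 2-[4-(2-bromo-3,4,5-trimethoxyphenoxy)-3,5-dimethoxyphenoxy]-1,3,5-trimethoxybenzene | COc1cc(OC)c(Oc2cc(OC)c(Oc3cc(OC)c(OC)c(OC)c3Br)c(OC)c2)c(OC)c1
F3 | step 9 | 5-(benzyloxy)-2-(2-bromo-3,4,5-trimethoxyphenoxy)-1,3-dimethoxybenzene | COc1cc(OCc2ccccc2)cc(OC)c1Oc1cc(OC)c(OC)c(OC)c1Br
F4 | step 14 | ABCD tetramer aldehyde (15 with iodine replaced by the 4-formyl-3,5-dimethoxyphenoxy group) | COc1cc(OC)c(Oc2cc(OC)c(Oc3cc(OC)c(OC)c(OC)c3Oc3cc(OC)c(C=O)c(OC)c3)c(OC)c2)c(OC)c1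
F5 | step 14 | ABCD tetramer formate | COc1cc(OC)c(Oc2cc(OC)c(Oc3cc(OC)c(OC)c(OC)c3Oc3cc(OC)c(OC=O)c(OC)c3)c(OC)c2)c(OC)c1
F6 | step 14 | ABCD tetramer phenol (hydroxyl at C4 of ring D) | COc1cc(OC)c(Oc2cc(OC)c(Oc3cc(OC)c(OC)c(OC)c3Oc3cc(OC)c(O)c(OC)c3)c(OC)c2)c(OC)c1
F7 | step 14 | potassium phenoxide of the ABCD tetramer | COc1cc(OC)c(Oc2cc(OC)c(Oc3cc(OC)c(OC)c(OC)c3Oc3cc(OC)c([O-])c(OC)c3)c(OC)c2)c(OC)c1.[K+]
F8 | step 14 | potassium salt of the ABCDE pentamer carbanion at C6 of ring E | COc1cc(OC)c(Oc2cc(OC)c(Oc3cc(OC)c(OC)c(OC)c3Oc3cc(OC)c(Oc4cc(OC)c(OC)c(OC)[c-]4)c(OC)c3)c(OC)c2)c(OC)c1.[K+]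
F9 | step 14 | ABCDE pentamer iodide (iodine at C6 of ring E) | COc1cc(OC)c(Oc2cc(OC)c(Oc3cc(OC)c(OC)c(OC)c3Oc3cc(OC)c(Oc4cc(OC)c(OC)c(OC)c4I)c(OC)c3)c(OC)c2)c(OC)c1
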